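## Retrosynthetic overview

1. The target gambiriin comes from one-pot hydrogenolysis (eight O-benzyl groups, two aryl bromides) of a protected dimer.
2. Key disconnection: the benzylic C–aryl bond from C2 of the ring-C-opened (upper) unit to C6 of the intact (lower) flavan. It is made by a visible-light photoredox, stereoinvertive arylative opening of ring C, in which two molecules of one monomer react, one as radical-cation electrophile and one as C6 nucleophile.
3. Monomer: 8-bromo-5,7,3',4'-tetra-O-benzyl-(+)-catechin. The C8 bromine blocks the normally preferred site, so only C6 can attack.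
4. The monomer comes from (+)-catechin (1) by O-benzylation and C8 bromination. All four stereocentres are those of 1: three untouched, the diarylmethine formed by inversion at C2.
5. Ring order: no ring is built. Rings A, B and C of the lower unit come intact from 1; ring C of the upper unit is opened in the key step.

Assumption: the target is taken exactly as the SMILES given (C6-linked; lower unit 2R,3S; side chain 1R,2S).

## Route

Step 1
Reactants: 1 (+)-catechin; 2 benzyl bromide
Product: 3 5,7,3',4'-tetra-O-benzyl-(+)-catechin
Conditions: BnBr (4.4 equiv), K2CO3 (4.5 equiv), DMF, 0 °C to rt, argon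
Reagents that add atoms: benzyl bromide, BrCc1ccccc1
Why: Williamson ether synthesis; K2CO3 deprotonates only the four phenols, so the secondary 3-OH stays free and both stereocentres are untouched.

Step 2
Reactants: 3 5,7,3',4'-tetra-O-benzyl-(+)-catechin; 4 N-bromosuccinimide
Product: 5 8-bromo-5,7,3',4'-tetra-O-benzyl-(+)-catechin
Conditions: NBS (1.05 equiv), CH2Cl2, −78 °C to rt
Reagents that add atoms: N-bromosuccinimide, O=C1CCC(=O)N1Br
Why: Electrophilic aromatic bromination; in the tetrabenzyl ether C8 (between the ring oxygen and one OBn) is far more accessible than C6 (between two OBn), so the 8-bromide forms cleanly, and this bromine later forces bond formation at C6.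

Step 3
Reactants: 5 8-bromo-5,7,3',4'-tetra-O-benzyl-(+)-catechin (two molecules, one as electrophile, one as C6 nucleophile)
Product: 6 (2R,3S)-5,7-bis(benzyloxy)-2-[3,4-bis(benzyloxy)phenyl]-6-{(1R,2S)-1-[3,4-bis(benzyloxy)phenyl]-3-[4,6-bis(benzyloxy)-3-bromo-2-hydroxyphenyl]-2-hydroxypropyl}-8-bromochroman-3-ol
Conditions: 9-mesityl-3,6-di-tert-butyl-10-phenylacridinium tetrafluoroborate (5 mol%), 450 nm LEDs, 1,1,1,3,3,3-hexafluoropropan-2-ol (HFIP)/CH2Cl2 1:1, 0.3 M, argon, 10 °C; stop near 60% conversion, recycle 5
Reagents that add atoms: none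
Why: Proposed new method: the excited acridinium (about +2.0 V vs SCE) oxidises 5 (estimated +1.4 V) to its arene radical cation, whose benzylic C2–O1 bond is weakened much as the C–O bond of an alkoxyamine radical cation; C6 of a second, neutral 5 (the only electron-rich aromatic CH left, because C8 carries Br) attacks C2 anti to the departing O1 in a three-electron SN2 step that releases the ring A aryloxyl radical, the Wheland intermediate loses H+, and the acridinyl radical (about −0.6 V) reduces the aryloxyl radical to the phenol, closing a redox-neutral cycle that consumes no oxidant or acid and leaves the aryl bromides alone (not reducible at −0.6 V, transparent at 450 nm); inversion at the catechin-derived C2 gives the (1R) diarylmethine, and if the step drifts toward a free benzylic cation the tethered leaving group and allylic 1,3-strain (attack anti to the CH2-aryl arm) favour the same face, so the new stereocentre is set by the purchased ones; HFIP prolongs radical-cation lifetime and slows C–H deprotonation; closest known reaction types: stereoinvertive nucleophilic ring opening of arylcyclopropane radical cations under photoredox catalysis, and carbocation generation by mesolytic C–O cleavage of alkoxyamine radical cations followed by Friedel–Crafts capture.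

Step 4
Reactants: 6 protected dibromo dimer
Product: 7 target gambiriin, (2R,3S)-2-(3,4-dihydroxyphenyl)-6-[(1R,2S)-1-(3,4-dihydroxyphenyl)-2-hydroxy-3-(2,4,6-trihydroxyphenyl)propyl]chroman-3,5,7-triol
Conditions: H2 (1 atm), Pd(OH)2/C, NaOAc (3 equiv), THF/MeOH/H2O 10:10:1, rt; filter under argon, Sephadex LH-20
Reagents that add atoms: none
Why: Heterogeneous catalytic hydrogenolysis; Pd(OH)2/C cleaves the eight benzyl ethers and, with NaOAc as HBr trap, both aryl C–Br bonds in one operation, while the stereocentres, the diarylmethine C–C bonds and the ring C ether of the lower unit are not touched.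

## Compound list

1 | (+)-catechin, (2R,3S)-2-(3,4-dihydroxyphenyl)chroman-3,5,7-triol | Oc1cc(O)c2C[C@H](O)[C@@H](c3ccc(O)c(O)c3)Oc2c1 | starting material
2 | benzyl bromide | BrCc1ccccc1 | starting material
3 | 5,7,3',4'-tetra-O-benzyl-(+)-catechin, (2R,3S)-5,7-bis(benzyloxy)-2-[3,4-bis(benzyloxy)phenyl]chroman-3-ol | c1ccccc1COc1cc(OCc2ccccc2)c2C[C@H](O)[C@@H](c3ccc(OCc4ccccc4)c(OCc4ccccc4)c3)Oc2c1 | intermediate
4 | N-bromosuccinimide | O=C1CCC(=O)N1Br | starting material
5 | 8-bromo-5,7,3',4'-tetra-O-benzyl-(+)-catechin, (2R,3S)-5,7-bis(benzyloxy)-2-[3,4-bis(benzyloxy)phenyl]-8-bromochroman-3-ol | c1ccccc1COc1cc(OCc2ccccc2)c2C[C@H](O)[C@@H](c3ccc(OCc4ccccc4)c(OCc4ccccc4)c3)Oc2c1Br | intermediate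
6 | (2R,3S)-5,7-bis(benzyloxy)-2-[3,4-bis(benzyloxy)phenyl]-6-{(1R,2S)-1-[3,4-bis(benzyloxy)phenyl]-3-[4,6-bis(benzyloxy)-3-bromo-2-hydroxyphenyl]-2-hydroxypropyl}-8-bromochroman-3-ol | c1ccccc1COc1cc(OCc2ccccc2)c(C[C@H](O)[C@H](c2ccc(OCc3ccccc3)c(OCc3ccccc3)c2)c2c(OCc3ccccc3)c(Br)c3c(c2OCc2ccccc2)C[C@H](O)[C@@H](c2ccc(OCc4ccccc4)c(OCc4ccccc4)c2)O3)c(O)c1Br | intermediate
7 | target gambiriin, (2R,3S)-2-(3,4-dihydroxyphenyl)-6-[(1R,2S)-1-(3,4-dihydroxyphenyl)-2-hydroxy-3-(2,4,6-trihydroxyphenyl)propyl]chroman-3,5,7-triol | Oc1cc(O)c(C[C@H](O)[C@H](c2ccc(O)c(O)c2)c2c(O)cc3c(c2O)C[C@H](O)[C@@H](c2ccc(O)c(O)c2)O3)c(O)c1 | target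

## Step count and risks

Total step count: 4. Longest linear sequence: 4 steps (1 → 3 → 5 → 6 → 7).

Three steps most likely to fail:

**Step 3 (the proposed new step).** Risks:
- back electron transfer outrunning substitution;
- attack of the nucleophile on the oxidised arene ring instead of C2;
- C2 epimerisation of recovered 5 by opening and reclosure;
- a second alkylation at the free CH of the new phenol ring (trimer), or oxidation of the new phenol by the excited catalyst.

Fallback, known chemistry, from 5 back to the route at 7: give up the protected photoredox coupling and use the ground-state quinone methide condensation by which unprotected catechin is known to form chalcane–flavan dimers in hot water, keeping the bromine block. Cleave the benzyl ethers of 5 without touching the bromide (BCl3, pentamethylbenzene, CH2Cl2, −78 °C) to give 8-bromo-(+)-catechin F2. Heat F2 in degassed water (pH about 6, 90 °C, partial conversion) so that the ring B quinone methide formed by thermal O1–C2 heterolysis is captured at C6 of a second molecule, giving 8-bromo-6-[(1R,2S)-3-(3-bromo-2,4,6-trihydroxyphenyl)-1-(3,4-dihydroxyphenyl)-2-hydroxypropyl]-(+)-catechin F3. Hydrodebrominate F3 (H2, Pd/C, NaOAc, MeOH) to reach 7. Facial control then rests only on allylic 1,3-strain, and some C2 epimerisation of the flavan is expected, so the (1S) epimer and epimerised material must be removed by reversed-phase chromatography.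

**Step 4.** Risks:
- bromide released early poisons the catalyst and debenzylation stalls;
- one C–Br survives;
- ring C of the lower unit is hydrogenolysed;
- the free polyphenol oxidises in air.

Fallback, from 6 back to the route at 7: separate the two reductions. First remove both bromides under homogeneous transfer conditions that leave benzyl ethers alone (Pd(OAc)2, SPhos, HCO2Na, DMF, 80 °C), giving the octabenzyl ether (2R,3S)-5,7-bis(benzyloxy)-2-[3,4-bis(benzyloxy)phenyl]-6-{(1R,2S)-1-[3,4-bis(benzyloxy)phenyl]-3-[4,6-bis(benzyloxy)-2-hydroxyphenyl]-2-hydroxypropyl}chroman-3-ol F4. Then hydrogenolyse F4 in neutral, halide-free medium (H2, Pd(OH)2/C, THF/MeOH) to 7.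

**Step 1.** Risks:
- C-benzylation of the phloroglucinol ring;
- partial 3-O-benzylation;
- air oxidation of the catecholate in DMF.

Fallback, from 1 back to the route at 3: exchange acetate for benzyl instead of alkylating the free polyphenol. Acetylate 1 fully (Ac2O, pyridine) to crystalline (+)-catechin pentaacetate F1. Treat F1 with BnBr (2) and K2CO3 in DMF/MeOH at 40 °C: methanolysis releases each phenoxide slowly and it is benzylated at once, while the 3-acetate is cleaved but the alcohol is not alkylated, giving 3.

## Further compounds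

F1 | step 1 | (+)-catechin pentaacetate | CC(=O)Oc1cc(OC(C)=O)c2C[C@H](OC(C)=O)[C@@H](c3ccc(OC(C)=O)c(OC(C)=O)c3)Oc2c1
F2 | step 3 | 8-bromo-(+)-catechin | Oc1cc(O)c2C[C@H](O)[C@@H](c3ccc(O)c(O)c3)Oc2c1Br
F3 | step 3 | 8-bromo-6-[(1R,2S)-3-(3-bromo-2,4,6-trihydroxyphenyl)-1-(3,4-dihydroxyphenyl)-2-hydroxypropyl]-(+)-catechin | Oc1cc(O)c(C[C@H](O)[C@H](c2ccc(O)c(O)c2)c2c(O)c(Br)c3c(c2O)C[C@H](O)[C@@H](c2ccc(O)c(O)c2)O3)c(O)c1Br
F4 | step 4 | (2R,3S)-5,7-bis(benzyloxy)-2-[3,4-bis(benzyloxy)phenyl]-6-{(1R,2S)-1-[3,4-bis(benzyloxy)phenyl]-3-[4,6-bis(benzyloxy)-2-hydroxyphenyl]-2-hydroxypropyl}chroman-3-ol | c1ccccc1COc1cc(OCc2ccccc2)c(C[C@H](O)[C@H](c2ccc(OCc3ccccc3)c(OCc3ccccc3)c2)c2c(OCc3ccccc3)cc3c(c2OCc2ccccc2)C[C@H](O)[C@@H](c2ccc(OCc4ccccc4)c(OCc4ccccc4)c2)O3)c(O)c1
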